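The terminal unit's ring C is the disconnection. A protected trimer is capped at C4 of its lowest unit with a symmetric phloroglucinol ring, which becomes ring A of the terminal unit. In the key step the lone free phenol of this cap, para to the interflavan carbon, is etherified with an erythro epoxy alcohol (O1–C2, with inversion), and the epoxide is then opened 6-endo by the adjacent ring carbon (C4–C4a), in one flask. Because O1 is para to the interflavan carbon and the two ortho carbons (future C4a and C8) are equivalent, the 4→6 linkage follows without a regioselective coupling.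

Key step: step 16

Remark: the target is read as epicatechin-(4β→6)-epiafzelechin-(4β→8)-epicatechin-(4β→6)-epicatechin (units 1 to 4 from the top), every unit 2R,3R (2,3-cis) and every interflavan bond 3,4-trans.
Assumption: (−)-epiafzelechin is taken as a purchasable catalogue natural product.

Step 1
Reactants: 1 (−)-epicatechin
Product: 2 3,5,7,3',4'-penta-O-benzyl-(−)-epicatechin
Conditions: BnBr, NaH, DMF, −20 °C → rt
Reagents that add atoms: benzyl bromide, BrCc1ccccc1
Why: Williamson etherification: NaH forms the four phenoxides and the C3 alkoxide, which BnBr should benzylate at low temperature before any base-induced change at C2, so the 2R,3R centres are kept.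

Step 2
Reactants: 2 penta-O-benzylepicatechin
Product: 3 4β-(2-ethoxyethoxy)-3,5,7,3',4'-penta-O-benzylepicatechin (3,4-trans)
Conditions: DDQ, HOCH2CH2OEt, CH2Cl2, rt
Reagents that add atoms: 2-ethoxyethanol, CCOCCO
Why: DDQ benzylic oxidation: hydride abstraction from C4, assisted by the 5- and 7-benzyloxy groups, gives a quinone-methide-type cation that 2-ethoxyethanol should trap anti to the 3-benzyloxy and 2-aryl groups, which sets the 4β ether.

Step 3
Reactants: 3 4β-(2-ethoxyethoxy)-penta-O-benzylepicatechin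
Product: 4 6,8-dibromo-4β-(2-ethoxyethoxy)-3,5,7,3',4'-penta-O-benzylepicatechin (electrophile for unit 1)
Conditions: NBS (2.1 equiv), CH2Cl2, −40 → 0 °C
Reagents that add atoms: N-bromosuccinimide, O=C1CCC(=O)N1Br
Why: Electrophilic aromatic bromination: the phloroglucinol-type ring A is far more reactive than the catechol ring, so NBS should brominate C8 and then C6, blocking both nucleophilic positions of the future top unit.

Step 4
Reactants: 5 (−)-epiafzelechin
Product: 6 3,5,7,4'-tetra-O-benzyl-(−)-epiafzelechin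
Conditions: BnBr, NaH, DMF, −20 °C → rt
Reagents that add atoms: benzyl bromide, BrCc1ccccc1
Why: Williamson etherification of the three phenoxides and the C3 alkoxide, as in step 1, with the 2R,3R centres kept.

Step 5
Reactants: 6 tetra-O-benzylepiafzelechin
Product: 7 4β-(2-ethoxyethoxy)-3,5,7,4'-tetra-O-benzylepiafzelechin (3,4-trans)
Conditions: DDQ, HOCH2CH2OEt, CH2Cl2, rt
Reagents that add atoms: 2-ethoxyethanol, CCOCCO
Why: DDQ benzylic oxidation at C4 with capture of the cation by the alcohol anti to the 3-benzyloxy group, as in step 2, gives the 4β ether.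

Step 6
Reactants: 7 4β-(2-ethoxyethoxy)-tetra-O-benzylepiafzelechin
Product: 8 8-bromo-4β-(2-ethoxyethoxy)-3,5,7,4'-tetra-O-benzylepiafzelechin
Conditions: NBS (1.0 equiv), CH2Cl2, −78 °C
Reagents that add atoms: N-bromosuccinimide, O=C1CCC(=O)N1Br
Why: Electrophilic aromatic bromination: one equivalent of NBS at low temperature should brominate C8, the more reactive position next to O1, leaving C6 as the only free ring-A carbon.

Step 7
Reactants: 8 8-bromo-4β-(2-ethoxyethoxy)-tetra-O-benzylepiafzelechin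
Product: 9 8-bromo-4β-(2,6-dimethylphenylthio)-3,5,7,4'-tetra-O-benzylepiafzelechin (nucleophile for unit 2)
Conditions: 2,6-Me2C6H3SH, BF3·OEt2, CH2Cl2, −78 → −20 °C
Reagents that add atoms: 2,6-dimethylbenzenethiol, Cc1cccc(C)c1S
Why: Lewis-acid SN1 substitution: BF3·OEt2 ionizes the C4 ether and the thiol should add anti to the 3-benzyloxy group to give the 4β thioether, a hindered leaving group that stays inert to hard Lewis acids.

Step 8
Reactants: 4 dibromo electrophile of unit 1; 9 bromo sulfide of unit 2 (in excess)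
Product: 10 dimer [6,8-dibromo-penta-O-benzylepicatechin]-(4β→6)-[8-bromo-4β-(2,6-dimethylphenylthio)-tetra-O-benzylepiafzelechin]
Conditions: BF3·OEt2, 4 Å MS, CH2Cl2, −78 → −30 °C
Reagents that add atoms: none
Why: Friedel–Crafts alkylation by a flavan-4-yl cation: BF3·OEt2 ionizes only the oxygen leaving group of 4 while the sulfide of 9 stays intact; because 4 is brominated at C6 and C8 and 9 at C8, the only nucleophilic ring-A carbon is C6 of 9, and attack anti to the 3-benzyloxy and 2-aryl groups of the cation should set the 4β (3,4-trans) interflavan bond.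

Step 9
Reactants: 3 4β-(2-ethoxyethoxy)-penta-O-benzylepicatechin; 11 phloroglucinol (large excess)
Product: 12 4β-(2,4,6-trihydroxyphenyl)-3,5,7,3',4'-penta-O-benzylepicatechin
Conditions: BF3·OEt2, THF–CH2Cl2, −20 → 0 °C
Reagents that add atoms: none
Why: Friedel–Crafts alkylation: the cation from 3 should be captured by excess phloroglucinol, whose three ring carbons are equivalent so that one regioisomer forms, anti to the 3-benzyloxy group (4β).

Step 10
Reactants: 12 phloroglucinol adduct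
Product: 13 4β-[2,6-dihydroxy-4-(pivaloyloxy)phenyl]-3,5,7,3',4'-penta-O-benzylepicatechin
Conditions: PivCl (1.0 equiv), Et3N, CH2Cl2, −40 °C
Reagents that add atoms: pivaloyl chloride, CC(C)(C)C(Cl)=O
Why: Site-selective O-acylation: the bulky acyl chloride should react at the phenol para to the flavanyl carbon, the only one not flanked by the C4 substituent, which marks the oxygen that becomes O1 of unit 4.

Step 11
Reactants: 13 monopivalate
Product: 14 4β-[2,6-bis(benzyloxy)-4-(pivaloyloxy)phenyl]-3,5,7,3',4'-penta-O-benzylepicatechin (nucleophile, unit 3 with cap)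
Conditions: BnBr, K2CO3, DMF, rt
Reagents that add atoms: benzyl bromide, BrCc1ccccc1
Why: Williamson etherification of the two remaining phenols; the aryl pivalate should survive K2CO3 in dry DMF and cannot migrate between meta-disposed oxygens.

Step 12
Reactants: 10 dimeric sulfide; 14 capped unit 3 (in excess)
Product: 15 protected trimer with cap: [unit 1]-(4β→6)-[unit 2]-(4β→8)-[penta-O-benzylepicatechin]-4β-[2,6-bis(benzyloxy)-4-(pivaloyloxy)phenyl]
Conditions: I2, Ag2O, 4 Å MS, CH2Cl2, −78 → −20 °C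
Reagents that add atoms: none
Why: Friedel–Crafts alkylation after soft (iodonium) activation of the C4–S bond: the dimeric cation should be captured by C8 of the flavan ring of 14, its most nucleophilic and least hindered position (the cap ring is deactivated by the pivalate, which also flanks both of its free carbons), anti to the 3-benzyloxy group of unit 2, which sets the 4β→8 bond.

Step 13
Reactants: 15 trimer pivalate
Product: 16 trimer phenol: as 15 but with a 2,6-bis(benzyloxy)-4-hydroxyphenyl cap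
Conditions: NaOMe, MeOH–THF, rt; aq. NH4Cl
Reagents that add atoms: none
Why: Base-mediated transesterification of the aryl pivalate frees the single phenol needed for the annulation, while benzyl ethers and aryl bromides are untouched.

Step 14
Reactants: 17 3,4-bis(benzyloxy)benzaldehyde
Product: 18 (±)-1-[3,4-bis(benzyloxy)phenyl]prop-2-en-1-ol
Conditions: CH2=CHMgBr, THF, −20 °C; aq. NH4Cl
Reagents that add atoms: vinylmagnesium bromide, C=C[Mg]Br
Why: Grignard 1,2-addition to the aldehyde gives the racemic secondary allylic alcohol.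

Step 15
Reactants: 18 racemic allylic alcohol
Product: 19 (S)-[3,4-bis(benzyloxy)phenyl][(2R)-oxiran-2-yl]methanol (erythro)
Conditions: Ti(OiPr)4 (cat.), L-(+)-DIPT, t-BuOOH (0.45 equiv), 4 Å MS, CH2Cl2, −20 °C
Reagents that add atoms: tert-butyl hydroperoxide, CC(C)(C)OO
Why: Sharpless kinetic resolution: with L-(+)-DIPT the (R)-enantiomer of 18 should be epoxidized much faster than the (S)-enantiomer and with erythro selectivity, so stopping below half conversion gives the (S)-carbinol/(2R)-oxirane product, the reagent setting the oxirane centre and the resolution selecting the carbinol centre.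

Step 16
Reactants: 16 trimer phenol; 19 erythro epoxy alcohol
Product: 21 protected tetramer (unit 4 formed, 3-OH of unit 4 free), via aryl ether epoxide 20 (not isolated)
Conditions: PPh3, DIAD, toluene, 0 °C → rt; then AuCl3 (cat.), AgOSO2CF3 (cat.), ClCH2CH2Cl, rt, same flask
Reagents that add atoms: none
Why: Under Mitsunobu conditions the only free hydroxyl of 16, the phenol para to the interflavan carbon, displaces the oxyphosphonium derivative of the (S)-carbinol of 19 with inversion (Mitsunobu aryl ether synthesis), which forms O1–C2 and sets C2 as R in ether 20; the gold/silver Lewis acid then activates the terminal epoxide and the ring carbon ortho to the new ether oxygen attacks its CH2 terminus (intramolecular Friedel–Crafts epoxide–arene alkylation, the known route to 3-chromanols), which forms C4–C4a. Ring C of unit 4 closes in the 6-endo mode at the epoxide, the arene carbon attacking the unsubstituted carbon so that the oxirane oxygen becomes the C3 hydroxyl. C3 keeps the R configuration of the oxirane carbon of 19, whose C–O bond is not touched, and the erythro relation of 19 together with the single inversion at C2 gives the 2,3-cis (epicatechin) pattern. The regiochemistry that makes the 4→6 linkage is secured by the substrate: only the para oxygen is free and the two carbons ortho to it are equivalent, so either closure gives the same product. The 6-endo over 5-exo preference rests on the unhindered CH2 terminus and on the internal oxirane carbon being hindered and deactivated by the adjacent aryloxy-bearing carbon, and O- rather than C-alkylation at C2 is enforced by the SN2 (not cationic) etherification.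

Step 17
Reactants: 21 protected tetramer
Product: 22 target tetramer CNP0103636.1
Conditions: H2 (1 atm), Pd(OH)2/C, NaOAc, THF–MeOH–H2O, rt
Reagents that add atoms: none
Why: Catalytic hydrogenolysis: Pd(OH)2/C should cleave the eighteen benzyl ethers and reduce the three aryl C–Br bonds, sodium acetate buffering the HBr so that the acid-labile interflavan bonds and all stereocentres are kept.

Compound list
1 | (−)-epicatechin, (2R,3R) | C1c2c(O)cc(O)cc2O[C@H](c2ccc(O)c(O)c2)[C@@H]1O | starting material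
2 | 3,5,7,3',4'-penta-O-benzyl-(−)-epicatechin | C1c2c(OCc3ccccc3)cc(OCc3ccccc3)cc2O[C@H](c2ccc(OCc3ccccc3)c(OCc3ccccc3)c2)[C@@H]1OCc1ccccc1 | intermediate
3 | 4β-(2-ethoxyethoxy)-3,5,7,3',4'-penta-O-benzylepicatechin (3,4-trans) | CCOCCO[C@H]1c2c(OCc3ccccc3)cc(OCc3ccccc3)cc2O[C@H](c2ccc(OCc3ccccc3)c(OCc3ccccc3)c2)[C@@H]1OCc1ccccc1 | intermediate
4 | 6,8-dibromo-4β-(2-ethoxyethoxy)-3,5,7,3',4'-penta-O-benzylepicatechin | CCOCCO[C@H]1c2c(OCc3ccccc3)c(Br)c(OCc3ccccc3)c(Br)c2O[C@H](c2ccc(OCc3ccccc3)c(OCc3ccccc3)c2)[C@@H]1OCc1ccccc1 | intermediate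
5 | (−)-epiafzelechin, (2R,3R) | C1c2c(O)cc(O)cc2O[C@H](c2ccc(O)cc2)[C@@H]1O | starting material
6 | 3,5,7,4'-tetra-O-benzyl-(−)-epiafzelechin | C1c2c(OCc3ccccc3)cc(OCc3ccccc3)cc2O[C@H](c2ccc(OCc3ccccc3)cc2)[C@@H]1OCc1ccccc1 | intermediate
7 | 4β-(2-ethoxyethoxy)-3,5,7,4'-tetra-O-benzylepiafzelechin | CCOCCO[C@H]1c2c(OCc3ccccc3)cc(OCc3ccccc3)cc2O[C@H](c2ccc(OCc3ccccc3)cc2)[C@@H]1OCc1ccccc1 | intermediate
8 | 8-bromo-4β-(2-ethoxyethoxy)-3,5,7,4'-tetra-O-benzylepiafzelechin | CCOCCO[C@H]1c2c(OCc3ccccc3)cc(OCc3ccccc3)c(Br)c2O[C@H](c2ccc(OCc3ccccc3)cc2)[C@@H]1OCc1ccccc1 | intermediate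
9 | 8-bromo-4β-(2,6-dimethylphenylthio)-3,5,7,4'-tetra-O-benzylepiafzelechin | Cc1cccc(C)c1S[C@H]1c2c(OCc3ccccc3)cc(OCc3ccccc3)c(Br)c2O[C@H](c2ccc(OCc3ccccc3)cc2)[C@@H]1OCc1ccccc1 | intermediate
10 | dimer: 6,8-dibromo-penta-O-benzylepicatechin-(4β→6)-[8-bromo-4β-(2,6-dimethylphenylthio)-tetra-O-benzylepiafzelechin] | Cc1cccc(C)c1S[C@H]1c2c(OCc3ccccc3)c([C@H]3c4c(OCc5ccccc5)c(Br)c(OCc5ccccc5)c(Br)c4O[C@H](c4ccc(OCc5ccccc5)c(OCc5ccccc5)c4)[C@@H]3OCc3ccccc3)c(OCc3ccccc3)c(Br)c2O[C@H](c2ccc(OCc3ccccc3)cc2)[C@@H]1OCc1ccccc1 | intermediate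
11 | phloroglucinol | Oc1cc(O)cc(O)c1 | starting material
12 | 4β-(2,4,6-trihydroxyphenyl)-3,5,7,3',4'-penta-O-benzylepicatechin | Oc1cc(O)c(c(O)c1)[C@H]1c2c(OCc3ccccc3)cc(OCc3ccccc3)cc2O[C@H](c2ccc(OCc3ccccc3)c(OCc3ccccc3)c2)[C@@H]1OCc1ccccc1 | intermediate
13 | 4β-[2,6-dihydroxy-4-(pivaloyloxy)phenyl]-3,5,7,3',4'-penta-O-benzylepicatechin | CC(C)(C)C(=O)Oc1cc(O)c(c(O)c1)[C@H]1c2c(OCc3ccccc3)cc(OCc3ccccc3)cc2O[C@H](c2ccc(OCc3ccccc3)c(OCc3ccccc3)c2)[C@@H]1OCc1ccccc1 | intermediate
14 | 4β-[2,6-bis(benzyloxy)-4-(pivaloyloxy)phenyl]-3,5,7,3',4'-penta-O-benzylepicatechin | CC(C)(C)C(=O)Oc1cc(OCc2ccccc2)c(c(OCc2ccccc2)c1)[C@H]1c2c(OCc3ccccc3)cc(OCc3ccccc3)cc2O[C@H](c2ccc(OCc3ccccc3)c(OCc3ccccc3)c2)[C@@H]1OCc1ccccc1 | intermediate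
15 | protected trimer with pivalate cap: units 1–3 fully benzylated, Br at C6 and C8 of unit 1 and C8 of unit 2, unit 3 bearing 4β-[2,6-bis(benzyloxy)-4-(pivaloyloxy)phenyl] | C(c6ccccc6)Oc1ccc([C@H]2Oc3c(Br)c(OCc6ccccc6)c([C@H]4c5c(OCc6ccccc6)c(Br)c(OCc6ccccc6)c(Br)c5O[C@H](c5ccc(OCc6ccccc6)c(OCc6ccccc6)c5)[C@@H]4OCc6ccccc6)c(OCc6ccccc6)c3[C@H](c3c(OCc6ccccc6)cc(OCc6ccccc6)c4c3O[C@H](c3ccc(OCc6ccccc6)c(OCc6ccccc6)c3)[C@H](OCc6ccccc6)[C@H]4c3c(OCc6ccccc6)cc(OC(=O)C(C)(C)C)cc3OCc6ccccc6)[C@H]2OCc6ccccc6)cc1 | intermediate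
16 | protected trimer with 2,6-bis(benzyloxy)-4-hydroxyphenyl cap | C(c6ccccc6)Oc1ccc([C@H]2Oc3c(Br)c(OCc6ccccc6)c([C@H]4c5c(OCc6ccccc6)c(Br)c(OCc6ccccc6)c(Br)c5O[C@H](c5ccc(OCc6ccccc6)c(OCc6ccccc6)c5)[C@@H]4OCc6ccccc6)c(OCc6ccccc6)c3[C@H](c3c(OCc6ccccc6)cc(OCc6ccccc6)c4c3O[C@H](c3ccc(OCc6ccccc6)c(OCc6ccccc6)c3)[C@H](OCc6ccccc6)[C@H]4c3c(OCc6ccccc6)cc(O)cc3OCc6ccccc6)[C@H]2OCc6ccccc6)cc1 | intermediate
17 | 3,4-bis(benzyloxy)benzaldehyde | O=Cc1ccc(OCc2ccccc2)c(OCc2ccccc2)c1 | starting material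
18 | (±)-1-[3,4-bis(benzyloxy)phenyl]prop-2-en-1-ol | OC(C=C)c1ccc(OCc2ccccc2)c(OCc2ccccc2)c1 | intermediate
19 | (S)-[3,4-bis(benzyloxy)phenyl][(2R)-oxiran-2-yl]methanol | O[C@@H](c1ccc(OCc2ccccc2)c(OCc2ccccc2)c1)[C@H]1CO1 | intermediate
20 | aryl ether epoxide: cap oxygen of 16 bonded to the (R)-benzylic carbon bearing 3,4-bis(benzyloxy)phenyl and (2R)-oxiran-2-yl | C(c6ccccc6)Oc1ccc([C@H]2Oc3c(Br)c(OCc6ccccc6)c([C@H]4c5c(OCc6ccccc6)c(Br)c(OCc6ccccc6)c(Br)c5O[C@H](c5ccc(OCc6ccccc6)c(OCc6ccccc6)c5)[C@@H]4OCc6ccccc6)c(OCc6ccccc6)c3[C@H](c3c(OCc6ccccc6)cc(OCc6ccccc6)c4c3O[C@H](c3ccc(OCc6ccccc6)c(OCc6ccccc6)c3)[C@H](OCc6ccccc6)[C@H]4c3c(OCc6ccccc6)cc(O[C@H](c4ccc(OCc6ccccc6)c(OCc6ccccc6)c4)[C@H]4CO4)cc3OCc6ccccc6)[C@H]2OCc6ccccc6)cc1 | intermediate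
21 | protected tetramer: eighteen benzyl ethers, Br at C6 and C8 of unit 1 and C8 of unit 2, free 3-OH on unit 4 (2R,3R) | C(c6ccccc6)Oc1ccc([C@H]2Oc3c(Br)c(OCc6ccccc6)c([C@H]4c5c(OCc6ccccc6)c(Br)c(OCc6ccccc6)c(Br)c5O[C@H](c5ccc(OCc6ccccc6)c(OCc6ccccc6)c5)[C@@H]4OCc6ccccc6)c(OCc6ccccc6)c3[C@H](c3c(OCc6ccccc6)cc(OCc6ccccc6)c4c3O[C@H](c3ccc(OCc6ccccc6)c(OCc6ccccc6)c3)[C@H](OCc6ccccc6)[C@H]4c3c(OCc6ccccc6)cc4c(c3OCc6ccccc6)C[C@@H](O)[C@@H](c3ccc(OCc6ccccc6)c(OCc6ccccc6)c3)O4)[C@H]2OCc6ccccc6)cc1 | intermediate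
22 | CNP0103636.1, epicatechin-(4β→6)-epiafzelechin-(4β→8)-epicatechin-(4β→6)-epicatechin | Oc1ccc([C@H]2Oc3cc(O)c([C@H]4c5c(O)cc(O)cc5O[C@H](c5ccc(O)c(O)c5)[C@@H]4O)c(O)c3[C@H](c3c(O)cc(O)c4c3O[C@H](c3ccc(O)c(O)c3)[C@H](O)[C@H]4c3c(O)cc4c(c3O)C[C@@H](O)[C@@H](c3ccc(O)c(O)c3)O4)[C@H]2O)cc1 | target

Total step count: 17.
Longest linear sequence: 9 steps (5 → 6 → 7 → 8 → 9 → 10 → 15 → 16 → 21 → 22; the branch 1 → 2 → 3 → 12 → 13 → 14 → 15 → 16 → 21 → 22 is equally long).

Steps most likely to fail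

Step 16. Two processes may spoil it. The electron-rich benzylic oxyphosphonium species may ionize during etherification, eroding the inversion at C2. Phosphine oxide and hydrazide may deactivate the Lewis acid, so that the epoxide of 20 stays open or closes 5-exo. The fallback sets out from 16 and 19 and gives up the one-flask cascade for two discrete operations. The Mitsunobu etherification is run alone and ether 20 is isolated by chromatography, which also removes any C2 epimer. Purified 20 is then closed in a separate, metal-free step by solvent-promoted Friedel–Crafts epoxide–arene alkylation in hexafluoroisopropanol (rt to 40 °C). The sequence comes back to the route at 21 and makes no compound outside the list.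

Step 12. The hindered dimeric cation may be captured only slowly by the bulky nucleophile. The iodonium promoter may then iodinate the electron-rich ring of 14, or the interflavan bond may be cleaved and scrambled. The fallback sets out from 10. The arylthio group is first exchanged for hydroxyl in the absence of the nucleophile (I2, Ag2O, wet THF) to give the dimeric C4 carbinol F1. F1 is then ionized by a hard Lewis acid (BF3·OEt2, CH2Cl2, −40 °C) in the presence of 14, so the nucleophile never meets an iodinating agent. The sequence comes back to the route at 15.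

Step 8. The bromine-deactivated, sulfide-bearing ring of 9 may attack sluggishly. The arylthio group may also transfer from 9 to the cation of 4, which would scramble the two electrophilic sites. The fallback sets out from 6 and defers the C4 leaving group of unit 2 until after the coupling. NBS at −78 °C gives 8-bromo-3,5,7,4'-tetra-O-benzylepiafzelechin F2. BF3·OEt2 coupling of 4 with excess F2 gives the C4-unsubstituted dimer F3. DDQ with 2-ethoxyethanol oxidizes its only C4 methylene to the dimeric 4β-(2-ethoxyethoxy) ether F4. F4 couples with 14 under BF3·OEt2 and comes back to the route at 15.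

Further compounds
F0 | step 16 | none | none
F1 | step 12 | dimeric C4 carbinol: 6,8-dibromo-penta-O-benzylepicatechin-(4β→6)-[8-bromo-4β-hydroxy-tetra-O-benzylepiafzelechin] | O[C@H]1c2c(OCc3ccccc3)c([C@H]3c4c(OCc5ccccc5)c(Br)c(OCc5ccccc5)c(Br)c4O[C@H](c4ccc(OCc5ccccc5)c(OCc5ccccc5)c4)[C@@H]3OCc3ccccc3)c(OCc3ccccc3)c(Br)c2O[C@H](c2ccc(OCc3ccccc3)cc2)[C@@H]1OCc1ccccc1
F2 | step 8 | 8-bromo-3,5,7,4'-tetra-O-benzylepiafzelechin | C1c2c(OCc3ccccc3)cc(OCc3ccccc3)c(Br)c2O[C@H](c2ccc(OCc3ccccc3)cc2)[C@@H]1OCc1ccccc1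
F3 | step 8 | C4-unsubstituted dimer: 6,8-dibromo-penta-O-benzylepicatechin-(4β→6)-[8-bromo-tetra-O-benzylepiafzelechin] | C1c2c(OCc3ccccc3)c([C@H]3c4c(OCc5ccccc5)c(Br)c(OCc5ccccc5)c(Br)c4O[C@H](c4ccc(OCc5ccccc5)c(OCc5ccccc5)c4)[C@@H]3OCc3ccccc3)c(OCc3ccccc3)c(Br)c2O[C@H](c2ccc(OCc3ccccc3)cc2)[C@@H]1OCc1ccccc1
F4 | step 8 | dimeric ether: 6,8-dibromo-penta-O-benzylepicatechin-(4β→6)-[8-bromo-4β-(2-ethoxyethoxy)-tetra-O-benzylepiafzelechin] | CCOCCO[C@H]1c2c(OCc3ccccc3)c([C@H]3c4c(OCc5ccccc5)c(Br)c(OCc5ccccc5)c(Br)c4O[C@H](c4ccc(OCc5ccccc5)c(OCc5ccccc5)c4)[C@@H]3OCc3ccccc3)c(OCc3ccccc3)c(Br)c2O[C@H](c2ccc(OCc3ccccc3)cc2)[C@@H]1OCc1ccccc1
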